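The route rests on the side-chain bond between C7, the methylidene carbon carried by ring carbon C5 of the cyclohexanone, and C8, the acyloxy-bearing CH next to it. This C7(=CH2)–C8(O) unit is an allylic alcohol retron. A ligand-controlled Nozaki–Hiyama–Kishi reaction therefore joins an alkenyl triflate cut from (S)-carvone (ring plus C7/C14, C6 oxygen in place) to 4-methylpent-3-enal (C8–C13). It makes the C7–C8 bond and the C8 stereocenter in one operation while the ring enone stays untouched. The precursor is a 2-substituted alkenyl triflate. Both angelates, the side-chain epoxide and the cis ring epoxide follow.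

Key step: step 6

Atom labels used below: ring C1 (C=O), C2 (C–CH3), C3, C4 (CH2), C5 (CH carrying the side chain), C6 (CH–O); side chain C7 (=C14H2), C8 (CH–O), C9 (CH2), C10 (epoxide CH), C11 (CMe2). Angelate = (2Z)-2-methylbut-2-enoate.
Assumption: the chiral oxazoline–sulfonamide ligand of step 6 and the D-fructose-derived ketone of step 9 are treated as purchasable reagents; the ligand enantiomer used is the one that delivers the alkenyl group to the Re face of the aldehyde.

Step 1
Reactants: 1 (S)-(+)-carvone
Product: 3 tert-butyldimethylsilyl dienol ether of carvone (2-silyloxy-1,3-diene), via lithium dienolate 2 (not isolated)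
Conditions: LDA, THF, −78 °C; then TBSCl, DMPU, −78 °C to rt
Reagents that add atoms: tert-butyldimethylsilyl chloride, CC(C)(C)[Si](C)(C)Cl
Why: Kinetic deprotonation of the enone at the α'-CH2 (C6) gives the cross-conjugated lithium dienolate, which is silylated on oxygen (silyl enol ether formation) without touching C5.

Step 2
Reactants: 3 silyl dienol ether
Product: 5 (5R,6R)-6-(tert-butyldimethylsilyloxy)carvone, via silyloxy epoxide 4 (not isolated)
Conditions: mCPBA (1 equiv), NaHCO3, CH2Cl2, −20 to 0 °C
Reagents that add atoms: 3-chloroperoxybenzoic acid, OOC(=O)c1cccc(Cl)c1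
Why: Rubottom oxidation, in which the peracid should attack the electron-rich C1=C6 enol ether bond (not the isopropenyl group) on the face anti to the C5 substituent and the silyloxy epoxide opens with 1,4-silyl shift to the α-silyloxy ketone, setting C6 with oxygen trans to the C5 group.

Step 3
Reactants: 5 6-silyloxycarvone
Product: 7 (5S,6R)-5-acetyl-6-(tert-butyldimethylsilyloxy)-2-methylcyclohex-2-en-1-one, via vicinal diol 6 (not isolated)
Conditions: OsO4 (cat.), NaIO4, 2,6-lutidine, dioxane/H2O 3:1, rt
Reagents that add atoms: osmium tetroxide (catalytic oxygen donor), O=[Os](=O)(=O)=O; sodium periodate (reoxidant and cleaving agent), [Na+].[O-]I(=O)(=O)=O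
Why: Lemieux–Johnson cleavage, in which osmylation should take the electron-rich 1,1-disubstituted alkene far faster than the electron-poor enone alkene and periodate cleaves the diol to the methyl ketone, the lutidine buffer keeping C5 from epimerising.

Step 4
Reactants: 7 acetyl enone
Product: 9 alkenyl triflate 1-[(1S,6R)-6-(tert-butyldimethylsilyloxy)-4-methyl-5-oxocyclohex-3-en-1-yl]ethenyl trifluoromethanesulfonate, via potassium enolate 8 (not isolated)
Conditions: KHMDS, THF, −78 °C, short enolate time; then N-(5-chloropyridin-2-yl)triflimide, −78 °C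
Reagents that add atoms: N-(5-chloropyridin-2-yl)-1,1,1-trifluoro-N-(trifluoromethylsulfonyl)methanesulfonamide, O=S(=O)(N(c1ccc(Cl)cn1)S(=O)(=O)C(F)(F)F)C(F)(F)F
Why: Kinetic enolisation of a methyl ketone with a bulky amide base should take the unhindered methyl protons in preference to the C5 methine and the silyloxy-bearing C6 methine, and O-triflation of the enolate at −78 °C gives the 2-substituted alkenyl triflate (enol triflate formation) with C5 and C6 unchanged.

Step 5
Reactants: 10 4-methylpent-3-en-1-ol
Product: 11 4-methylpent-3-enal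
Conditions: Dess–Martin periodinane, NaHCO3, CH2Cl2, 0 °C; used at once as a solution
Reagents that add atoms: none
Why: Dess–Martin oxidation of a primary alcohol under bicarbonate buffer should stop at the β,γ-unsaturated aldehyde without conjugation of the double bond.

Step 6
Reactants: 9 alkenyl triflate; 11 4-methylpent-3-enal
Product: 13 (5R,6R)-6-(tert-butyldimethylsilyloxy)-5-[(3S)-3-hydroxy-6-methylhepta-1,5-dien-2-yl]-2-methylcyclohex-2-en-1-one, via alkenylchromium(III) species 12 (not isolated)
Conditions: CrCl2, chiral oxazoline–sulfonamide ligand, Et3N, NiCl2 (cat.), THF, rt; aqueous work-up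
Reagents that add atoms: none
Why: Nozaki–Hiyama–Kishi reaction, in which Ni(0) inserts into the C–O bond of the alkenyl triflate, the alkenyl group passes to chromium(III) and adds to the aldehyde carbonyl to form the C7–C8 bond, and work-up releases the allylic alcohol. The closest known reaction type is the Ni/Cr-mediated coupling of 2-substituted alkenyl triflates and iodides with aliphatic aldehydes under a chiral sulfonamide ligand. No ring is closed. The only new stereocenter, C8, is set by the reagent: the ligand bound to chromium should shield one face of the coordinated aldehyde so that the alkenyl group arrives on the Re face, which gives 8S, while the resident C5 and C6 centers, separated from C8 by an sp2 carbon, are expected to exert little bias. The step needs chemoselectivity for the aldehyde over the ring enone carbonyl, which the low reactivity of alkenylchromium(III) toward ketones secures, and it needs the β,γ-unsaturated aldehyde to stay unconjugated, which the mild, weakly basic medium secures. The α-silyloxy ketone is kept as a silyl ether and not as an ester at this stage so that chromium(II) has no reducible α-acyloxy ketone to attack.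

Step 7
Reactants: 13 silyl ether
Product: 14 (5R,6R)-6-hydroxy-5-[(3S)-3-hydroxy-6-methylhepta-1,5-dien-2-yl]-2-methylcyclohex-2-en-1-one
Conditions: HF·pyridine, pyridine, THF, 0 °C
Reagents that add atoms: none
Why: Fluoride-driven cleavage of the α-keto silyl ether (Si–F bond formation) under buffered conditions should leave the allylic alcohol, the enone and both alkenes untouched, and no stereocenter is involved.

Step 8
Reactants: 14 diol
Product: 15 bis-angelate (C6 and C8 esters) of 14
Conditions: angelic acid, 2,4,6-trichlorobenzoyl chloride, Et3N, toluene, rt; then 14, 80 °C, no DMAP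
Reagents that add atoms: angelic acid, C/C=C(/C)C(=O)O
Why: Yamaguchi-type esterification through the angelic 2,4,6-trichlorobenzoic mixed anhydride without a nucleophilic catalyst should acylate both secondary hydroxyls while avoiding Z to E (angelate to tiglate) isomerisation, with retention at C6 and C8 because only O–acyl bonds are formed.

Step 9
Reactants: 15 bis-angelate
Product: 16 (10R)-10,11-epoxide of 15
Conditions: D-fructose-derived Shi ketone (30 mol%), Oxone, K2CO3, Bu4NHSO4 (cat.), MeCN/dimethoxymethane/aqueous buffer pH 10.5, 0 °C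
Reagents that add atoms: potassium peroxymonosulfate (Oxone), [K+].[O-]S(=O)(=O)OO
Why: Shi asymmetric epoxidation, in which the electrophilic chiral dioxirane should react only with the electron-rich trisubstituted C10=C11 alkene (enone, angelates and the ester-deactivated 1,1-disubstituted alkene being inert) and deliver oxygen through the spiro transition state to give the 10R epoxide under reagent control.

Step 10
Reactants: 16 epoxy enone
Product: 17 (1R)-allylic alcohol (C1–OH cis to the C5 side chain, trans to the C6 ester)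
Conditions: NaBH4, CeCl3·7H2O, MeOH, −78 °C; neutral quench
Reagents that add atoms: none
Why: Luche 1,2-reduction, in which hydride should attack the enone carbonyl axially, anti to the axial C6–H of the half-chair with the C5 and C6 substituents equatorial, giving the equatorial C1 alcohol, while the low temperature and neutral quench guard against acyl shift from O6 to O1.

Step 11
Reactants: 17 allylic alcohol
Product: 18 2,3-epoxy alcohol (ring epoxide syn to C1–OH and to the C5 side chain)
Conditions: VO(acac)2 (cat.), t-BuOOH, CH2Cl2, 0 °C to rt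
Reagents that add atoms: tert-butyl hydroperoxide, CC(C)(C)OO
Why: Vanadium-catalysed hydroxyl-directed epoxidation should deliver oxygen to C2=C3 on the face of the allylic C1–OH, setting C2 and C3 cis to the C5 side chain, while the other alkenes carry no free hydroxyl and are electron-poor or ester-deactivated.

Step 12
Reactants: 18 epoxy alcohol
Product: 19 target CNP0247177.1
Conditions: Dess–Martin periodinane, NaHCO3, CH2Cl2, 0 °C to rt
Reagents that add atoms: none
Why: Dess–Martin oxidation of the secondary epoxy alcohol to the α,β-epoxy ketone under buffered, non-epimerising conditions should complete the target without changing any stereocenter.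

Compound list
1 | (S)-(+)-carvone, (5S)-2-methyl-5-(prop-1-en-2-yl)cyclohex-2-en-1-one | CC1=CC[C@H](C(C)=C)CC1=O | starting material
2 | lithium (3S)-6-methyl-3-(prop-1-en-2-yl)cyclohexa-1,5-dien-1-olate (cross-conjugated dienolate) | CC1=CC[C@H](C(C)=C)C=C1O[Li] | intermediate
3 | tert-butyldimethyl{[(3S)-6-methyl-3-(prop-1-en-2-yl)cyclohexa-1,5-dien-1-yl]oxy}silane | CC1=CC[C@H](C(C)=C)C=C1O[Si](C)(C)C(C)(C)C | intermediate
4 | silyloxy epoxide of 3: C1–C6 oxirane bearing OTBS on C1, oxirane oxygen trans to the C5 isopropenyl group | C=C(C)[C@H]1CC=C(C)[C@]2(O[Si](C)(C)C(C)(C)C)O[C@H]12 | intermediate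
5 | (5R,6R)-6-[(tert-butyldimethylsilyl)oxy]-2-methyl-5-(prop-1-en-2-yl)cyclohex-2-en-1-one (C6–O trans to isopropenyl) | C=C(C)[C@H]1CC=C(C)C(=O)[C@@H]1O[Si](C)(C)C(C)(C)C | intermediate
6 | (5S,6R)-6-[(tert-butyldimethylsilyl)oxy]-5-(1,2-dihydroxypropan-2-yl)-2-methylcyclohex-2-en-1-one (either carbinol epimer) | OCC(C)(O)[C@H]1CC=C(C)C(=O)[C@@H]1O[Si](C)(C)C(C)(C)C | intermediate
7 | (5S,6R)-5-acetyl-6-[(tert-butyldimethylsilyl)oxy]-2-methylcyclohex-2-en-1-one | CC(=O)[C@H]1CC=C(C)C(=O)[C@@H]1O[Si](C)(C)C(C)(C)C | intermediate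
8 | potassium 1-[(1S,6R)-6-(tert-butyldimethylsilyloxy)-4-methyl-5-oxocyclohex-3-en-1-yl]ethen-1-olate (methyl-side enolate of 7) | C=C(O[K])[C@H]1CC=C(C)C(=O)[C@@H]1O[Si](C)(C)C(C)(C)C | intermediate
9 | 1-[(1S,6R)-6-(tert-butyldimethylsilyloxy)-4-methyl-5-oxocyclohex-3-en-1-yl]ethenyl trifluoromethanesulfonate | C=C(OS(=O)(=O)C(F)(F)F)[C@H]1CC=C(C)C(=O)[C@@H]1O[Si](C)(C)C(C)(C)C | intermediate
10 | 4-methylpent-3-en-1-ol | CC(C)=CCCO | starting material
11 | 4-methylpent-3-enal | CC(C)=CCC=O | intermediate
12 | alkenylchromium(III) dichloride derived from 9 (drawn without the chiral ligand and solvent on chromium) | C=C([Cr](Cl)Cl)[C@H]1CC=C(C)C(=O)[C@@H]1O[Si](C)(C)C(C)(C)C | intermediate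
13 | (5R,6R)-6-[(tert-butyldimethylsilyl)oxy]-5-[(3S)-3-hydroxy-6-methylhepta-1,5-dien-2-yl]-2-methylcyclohex-2-en-1-one | C=C([C@@H](O)CC=C(C)C)[C@H]1CC=C(C)C(=O)[C@@H]1O[Si](C)(C)C(C)(C)C | intermediate
14 | (5R,6R)-6-hydroxy-5-[(3S)-3-hydroxy-6-methylhepta-1,5-dien-2-yl]-2-methylcyclohex-2-en-1-one | C=C([C@@H](O)CC=C(C)C)[C@H]1CC=C(C)C(=O)[C@@H]1O | intermediate
15 | (3S)-2-[(1R,6R)-6-(angeloyloxy)-4-methyl-5-oxocyclohex-3-en-1-yl]-6-methylhepta-1,5-dien-3-yl angelate | C=C([C@H](CC=C(C)C)OC(=O)/C(C)=C\C)[C@H]1CC=C(C)C(=O)[C@@H]1OC(=O)/C(C)=C\C | intermediate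
16 | (2S)-1-[(2R)-3,3-dimethyloxiran-2-yl]-3-[(1R,6R)-6-(angeloyloxy)-4-methyl-5-oxocyclohex-3-en-1-yl]but-3-en-2-yl angelate | C=C([C@H](C[C@H]2OC2(C)C)OC(=O)/C(C)=C\C)[C@H]1CC=C(C)C(=O)[C@@H]1OC(=O)/C(C)=C\C | intermediate
17 | (2S)-1-[(2R)-3,3-dimethyloxiran-2-yl]-3-[(1R,5R,6R)-6-(angeloyloxy)-5-hydroxy-4-methylcyclohex-3-en-1-yl]but-3-en-2-yl angelate (ring OH cis to the side chain, trans to the ring ester) | C=C([C@H](C[C@H]2OC2(C)C)OC(=O)/C(C)=C\C)[C@H]1CC=C(C)[C@@H](O)[C@@H]1OC(=O)/C(C)=C\C | intermediate
18 | (2S)-1-[(2R)-3,3-dimethyloxiran-2-yl]-3-[(1S,2S,3R,4R,6R)-3-(angeloyloxy)-2-hydroxy-1-methyl-7-oxabicyclo[4.1.0]heptan-4-yl]but-3-en-2-yl angelate (ring epoxide, OH and side chain all cis) | C=C([C@H](C[C@H]2OC2(C)C)OC(=O)/C(C)=C\C)[C@H]1C[C@H]3O[C@@]3(C)[C@@H](O)[C@@H]1OC(=O)/C(C)=C\C | intermediate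
19 | CNP0247177.1, (2S)-1-[(2R)-3,3-dimethyloxiran-2-yl]-3-[(1R,3R,4R,6R)-3-(angeloyloxy)-1-methyl-2-oxo-7-oxabicyclo[4.1.0]heptan-4-yl]but-3-en-2-yl angelate | C=C([C@H](C[C@H]1OC1(C)C)OC(=O)/C(C)=C\C)[C@H]1C[C@H]2O[C@@]2(C)C(=O)[C@@H]1OC(=O)/C(C)=C\C | target

Total step count: 12. Longest linear sequence: 11 steps (steps 1–4 and 6–12 from (S)-carvone).

Steps most likely to fail

Step 4. What may go wrong: deprotonation at the C6 or C5 methine of the 1,4-diketone instead of the methyl group, followed by loss of silanolate and aromatisation, or aldol closure of the methyl enolate onto the ring ketone. The fallback sets out from 5 and returns at 15; it takes the ring carbonyl out of play before enolisation. Luche reduction of 5 should give the allylic alcohol (1R,5R,6R)-6-(tert-butyldimethylsilyloxy)-2-methyl-5-(prop-1-en-2-yl)cyclohex-2-en-1-ol F1. Silylation (TESCl, imidazole) gives the bis-silyl ether F2, and Lemieux–Johnson cleavage gives the mono-ketone F3. Kinetic enolisation and triflation, now with a single carbonyl, gives the alkenyl triflate F4. The same Ni/Cr coupling with 11 gives the allylic alcohol F5, and mixed-anhydride angeloylation of its only free hydroxyl gives the C8 angelate F6. HF·pyridine removes both silyl groups to give the diol F7. MnO2 oxidises only the allylic ring hydroxyl to give the hydroxy enone F8, and a second mixed-anhydride angeloylation gives 15.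

Step 6. What may go wrong: insufficient facial discrimination at the aldehyde, the ligand failing to override a mismatched bias of the substrate, so that C8 forms as a mixture; base-induced conjugation of the β,γ-unsaturated aldehyde is a second failure process. The fallback sets out from 9 and 11 and returns at 13; it corrects C8 by inversion instead of relying on the addition. The coupling is run without chiral ligand (CrCl2, NiCl2 cat., DMSO, rt) and the epimers are separated. The 8R allylic alcohol F9 is inverted by a Mitsunobu reaction with 4-nitrobenzoic acid (PPh3, DIAD, THF) to the 8S 4-nitrobenzoate F10, whose methanolysis (K2CO3, MeOH, 0 °C) gives 13. The 8S alcohol from the same coupling is 13 itself.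

Step 9. What may go wrong: hydrolysis or acyl shift of the α-acyloxy enone at pH 10.5, and incomplete face selectivity at an alkene remote from every resident stereocenter, giving C10 epimers that are hard to separate. The fallback sets out from 10 and returns at 16; it makes the epoxide on the small fragment before the union. Shi epoxidation of 10 gives (R)-2-(3,3-dimethyloxiran-2-yl)ethanol F11, and buffered Dess–Martin oxidation gives the epoxy aldehyde F12. The Ni/Cr coupling of F12 with 9 gives the epoxy allylic alcohol F13. Buffered fluoride (TBAF/AcOH) gives the epoxy diol F14, which is kept away from acid because a γ,δ-epoxy alcohol closes to a tetrahydrofuran. Mixed-anhydride bis-angeloylation gives 16.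

Further compounds
F1 | step 4 | (1R,5R,6R)-6-[(tert-butyldimethylsilyl)oxy]-2-methyl-5-(prop-1-en-2-yl)cyclohex-2-en-1-ol | C=C(C)[C@H]1CC=C(C)[C@@H](O)[C@@H]1O[Si](C)(C)C(C)(C)C
F2 | step 4 | C1 triethylsilyl ether of F1 (bis-silyl ether) | C=C(C)[C@H]1CC=C(C)[C@@H](O[Si](CC)(CC)CC)[C@@H]1O[Si](C)(C)C(C)(C)C
F3 | step 4 | methyl ketone from cleavage of the isopropenyl group of F2 | CC(=O)[C@H]1CC=C(C)[C@@H](O[Si](CC)(CC)CC)[C@@H]1O[Si](C)(C)C(C)(C)C
F4 | step 4 | alkenyl triflate of F3 | C=C(OS(=O)(=O)C(F)(F)F)[C@H]1CC=C(C)[C@@H](O[Si](CC)(CC)CC)[C@@H]1O[Si](C)(C)C(C)(C)C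
F5 | step 4 | (8S)-allylic alcohol from F4 and 11 | C=C([C@@H](O)CC=C(C)C)[C@H]1CC=C(C)[C@@H](O[Si](CC)(CC)CC)[C@@H]1O[Si](C)(C)C(C)(C)C
F6 | step 4 | C8 angelate of F5 | C=C([C@H](CC=C(C)C)OC(=O)/C(C)=C\C)[C@H]1CC=C(C)[C@@H](O[Si](CC)(CC)CC)[C@@H]1O[Si](C)(C)C(C)(C)C
F7 | step 4 | C1,C6 diol from desilylation of F6 | C=C([C@H](CC=C(C)C)OC(=O)/C(C)=C\C)[C@H]1CC=C(C)[C@@H](O)[C@@H]1O
F8 | step 4 | 6-hydroxy enone carrying the C8 angelate | C=C([C@H](CC=C(C)C)OC(=O)/C(C)=C\C)[C@H]1CC=C(C)C(=O)[C@@H]1O
F9 | step 6 | 8R epimer of 13 | C=C([C@H](O)CC=C(C)C)[C@H]1CC=C(C)C(=O)[C@@H]1O[Si](C)(C)C(C)(C)C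
F10 | step 6 | 8S 4-nitrobenzoate of 13 | C=C([C@H](CC=C(C)C)OC(=O)c2ccc(cc2)[N+](=O)[O-])[C@H]1CC=C(C)C(=O)[C@@H]1O[Si](C)(C)C(C)(C)C
F11 | step 9 | (R)-2-(3,3-dimethyloxiran-2-yl)ethanol | OCC[C@H]1OC1(C)C
F12 | step 9 | (R)-2-(3,3-dimethyloxiran-2-yl)acetaldehyde | O=CC[C@H]1OC1(C)C
F13 | step 9 | (5R,6R)-6-[(tert-butyldimethylsilyl)oxy]-5-{(3S)-4-[(2R)-3,3-dimethyloxiran-2-yl]-3-hydroxybut-1-en-2-yl}-2-methylcyclohex-2-en-1-one | C=C([C@@H](O)C[C@H]2OC2(C)C)[C@H]1CC=C(C)C(=O)[C@@H]1O[Si](C)(C)C(C)(C)C
F14 | step 9 | (5R,6R)-5-{(3S)-4-[(2R)-3,3-dimethyloxiran-2-yl]-3-hydroxybut-1-en-2-yl}-6-hydroxy-2-methylcyclohex-2-en-1-one | C=C([C@@H](O)C[C@H]2OC2(C)C)[C@H]1CC=C(C)C(=O)[C@@H]1O
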